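**Plan**
- Cuts: ring C is opened at C4–C4a (aryl anion onto a Weinreb amide). Ring A is then cut across C5–C6, C7–C8 and C4a–C5 into a 3-alkoxycyclobutenone (C5, C4a, C8a, C8, with its alkoxy oxygen as O1) and a geranyl siloxyalkyne (C6, C7). The O1–C8a vinylogous ester bond and the C3–C4 Claisen bond are cut last.
- Feature used: ring A is a phloroglucinol ring with oxygen on C5, C7 and C8a and geranyl on C6, para to O1. This is the pattern the two partners deliver, and either carbon ortho to O1 leads to the 6-geranyl flavanone.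
- Forward: ring B is bought, the C2–C3–C4 chain is attached by Claisen condensation, the carbinol is transferred onto the cyclobutenone, ring A is built by benzannulation, ring C is closed by Parham cyclisation, and fluoride frees the four phenols.
- Stereochemistry: the single stereocentre (C2, S) is set by Ru-catalysed asymmetric transfer hydrogenation of the β-keto amide. Its C–O bond is never broken afterwards.

Key step: step 7

Assumption: HC≡CMgBr (THF solution), 3-ethoxycyclobut-2-en-1-one and N-methoxy-N-methylacetamide are bought, and all steps are run under argon.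

**Step 1**
Reactants: 1 geranyl bromide; 2 ethynylmagnesium bromide
Product: 3 (E)-5,9-dimethyldeca-4,8-dien-1-yne
Conditions: HC≡CMgBr (2 equiv), CuCl (10 mol%), THF, 0 → 50 °C
Reagents that add atoms: none
Why: Copper-catalysed coupling of an alkynyl Grignard reagent with a primary allylic bromide substitutes at the unhindered CH2Br terminus, so the E alkene is kept and the skipped enyne should form directly.

**Step 2**
Reactants: 3 (E)-5,9-dimethyldeca-4,8-dien-1-yne
Product: 6 (E)-5,9-dimethyldeca-4,8-dien-1-ynyl triisopropylsilyl ether, via lithium acetylide 4 (not isolated), via lithium ynolate 5 (not isolated)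
Conditions: n-BuLi, THF, −78 °C; LiOOtBu (from t-BuOOH, LiN(SiMe3)2), −78 → 0 °C; iPr3SiOTf, −78 → 0 °C; H2O
Reagents that add atoms: tert-butyl hydroperoxide, CC(C)(C)OO; triisopropylsilyl trifluoromethanesulfonate, CC(C)[Si](OS(=O)(=O)C(F)(F)F)(C(C)C)C(C)C
Why: Oxygenation of a lithium acetylide by lithium tert-butyl peroxide gives the ynolate, which the bulky silyl triflate traps on oxygen (the standard route from terminal alkynes to silyl ynol ethers); the alkynyl proton is removed far faster than the allylic-propargylic CH2, so the enyne should not isomerise.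

**Step 3**
Reactants: 7 methyl 3,4-dihydroxybenzoate
Product: 8 methyl 3,4-bis(tert-butyldimethylsilyloxy)benzoate
Conditions: TBSCl (2.4 equiv), imidazole, DMF, rt
Reagents that add atoms: tert-butyldimethylsilyl chloride, CC(C)(C)[Si](C)(C)Cl
Why: Imidazole-promoted silylation of both catechol hydroxyls is routine and gives ethers that survive enolates, heat and organolithiums yet fall to fluoride at the end.

**Step 4**
Reactants: 8 methyl 3,4-bis(tert-butyldimethylsilyloxy)benzoate; 9 N-methoxy-N-methylacetamide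
Product: 11 3-[3,4-bis(tert-butyldimethylsilyloxy)phenyl]-N-methoxy-N-methyl-3-oxopropanamide, via lithium amide enolate 10 (not isolated)
Conditions: 9 (2.2 equiv), LiN(iPr)2 (2.2 equiv), THF, −78 °C; then 8, −78 → −30 °C; AcOH
Reagents that add atoms: none
Why: Crossed Claisen condensation: the amide is fully enolised before the non-enolisable aryl ester is added, and deprotonation of the β-keto amide by the second equivalent of enolate drives the acylation and blocks a second addition.

**Step 5**
Reactants: 11 3-[3,4-bis(tert-butyldimethylsilyloxy)phenyl]-N-methoxy-N-methyl-3-oxopropanamide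
Product: 12 (S)-3-[3,4-bis(tert-butyldimethylsilyloxy)phenyl]-3-hydroxy-N-methoxy-N-methylpropanamide
Conditions: RuCl[(S,S)-TsDPEN](p-cymene) (1 mol%), HCO2H/Et3N (5:2), EtOAc, 35 °C
Reagents that add atoms: none
Why: Noyori asymmetric transfer hydrogenation of an aryl ketone: hydride and proton are delivered through the six-membered Ru–H/N–H transition state with the aryl ring against the η6-arene, and the (S,S)-ligand should give the (S)-carbinol, to be confirmed by Mosher ester analysis.

**Step 6**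
Reactants: 12 (S)-3-[3,4-bis(tert-butyldimethylsilyloxy)phenyl]-3-hydroxy-N-methoxy-N-methylpropanamide; 13 3-ethoxycyclobut-2-en-1-one
Product: 14 (S)-3-[3,4-bis(tert-butyldimethylsilyloxy)phenyl]-N-methoxy-N-methyl-3-[(3-oxocyclobut-1-en-1-yl)oxy]propanamide
Conditions: 13 (3 equiv), PPTS (10 mol%), 5 Å molecular sieves, toluene, 40 °C
Reagents that add atoms: none
Why: Acid-catalysed alkoxy exchange of a vinylogous ester (the alcohol adds to C3 of the O-protonated enone and ethanol leaves, trapped by the sieves); the carbinol C–O bond is not involved, so the S configuration should be retained.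

**Step 7**
Reactants: 14 (S)-3-[3,4-bis(tert-butyldimethylsilyloxy)phenyl]-N-methoxy-N-methyl-3-[(3-oxocyclobut-1-en-1-yl)oxy]propanamide; 6 (E)-5,9-dimethyldeca-4,8-dien-1-ynyl triisopropylsilyl ether
Product: 19 (S)-3-[3,4-bis(tert-butyldimethylsilyloxy)phenyl]-3-{4-[(E)-3,7-dimethylocta-2,6-dienyl]-3-hydroxy-5-(triisopropylsilyloxy)phenoxy}-N-methoxy-N-methylpropanamide, via vinylketene 15 (not isolated), via vinylcyclobutenone 16 (not isolated), via dienylketene 17 (not isolated), via cyclohexadienone 18 (not isolated)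
Conditions: 6 (2 equiv), toluene, 80 → 110 °C, sealed tube
Reagents that add atoms: none
Why: Heat opens cyclobutenone 14 by four-electron electrocyclic cleavage to vinylketene 15, whose ketene carbon is attacked by the geranyl-bearing, nucleophilic carbon of siloxyalkyne 6 in a [2+2] cycloaddition to give vinylcyclobutenone 16. A second four-electron opening gives dienylketene 17, and ring A closes by six-electron electrocyclisation between the ketene carbon and the terminal CH2 to dienone 18, which tautomerises to phenol 19. This is the Danheiser benzannulation as used with siloxyalkynes, here with a 3-alkoxycyclobutenone, whose vinylogous ester stabilisation should raise the temperature of the first opening without changing its course. No stereocentre is created, and the neutral thermal conditions should leave the benzylic C–O stereocentre, the Weinreb amide, the silyl ethers and the geranyl alkenes untouched. The selectivity needed is the orientation of the [2+2] step; the polarisation of the silyl ynol ether fixes it, placing geranyl between the new OH and the silyloxy group and para to the chiral ether oxygen. Excess 6 should keep phenol 19 from being acylated by ketene 15.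

**Step 8**
Reactants: 19 (S)-3-[3,4-bis(tert-butyldimethylsilyloxy)phenyl]-3-{4-[(E)-3,7-dimethylocta-2,6-dienyl]-3-hydroxy-5-(triisopropylsilyloxy)phenoxy}-N-methoxy-N-methylpropanamide
Product: 20 (S)-3-[3,4-bis(tert-butyldimethylsilyloxy)phenyl]-3-{4-[(E)-3,7-dimethylocta-2,6-dienyl]-3,5-bis(triisopropylsilyloxy)phenoxy}-N-methoxy-N-methylpropanamide
Conditions: iPr3SiCl, imidazole, DMAP (cat.), DMF, rt
Reagents that add atoms: triisopropylsilyl chloride, CC(C)[Si](Cl)(C(C)C)C(C)C
Why: Silylation of a phenol removes the acidic proton before the lithiation, shields the oxygen next to geranyl from the iodinating agent, and makes the two free ring A positions equivalent.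

**Step 9**
Reactants: 20 (S)-3-[3,4-bis(tert-butyldimethylsilyloxy)phenyl]-3-{4-[(E)-3,7-dimethylocta-2,6-dienyl]-3,5-bis(triisopropylsilyloxy)phenoxy}-N-methoxy-N-methylpropanamide
Product: 21 (S)-3-[3,4-bis(tert-butyldimethylsilyloxy)phenyl]-3-{4-[(E)-3,7-dimethylocta-2,6-dienyl]-2-iodo-3,5-bis(triisopropylsilyloxy)phenoxy}-N-methoxy-N-methylpropanamide
Conditions: NIS (1.05 equiv), MeCN/CH2Cl2, 0 °C, dark
Reagents that add atoms: N-iodosuccinimide, O=C1CCC(=O)N1I
Why: Electrophilic aromatic iodination of a 1,3,5-trioxygenated arene: each free position is ortho to two oxygens and para to the third, the two are interchanged by rotation about the aryl–O bond so one monoiodide should result, and in an aprotic, acid-free medium the reversible iodonium formation at the geranyl alkenes finds no nucleophile.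

**Step 10**
Reactants: 21 (S)-3-[3,4-bis(tert-butyldimethylsilyloxy)phenyl]-3-{4-[(E)-3,7-dimethylocta-2,6-dienyl]-2-iodo-3,5-bis(triisopropylsilyloxy)phenoxy}-N-methoxy-N-methylpropanamide
Product: 24 (S)-2-[3,4-bis(tert-butyldimethylsilyloxy)phenyl]-6-[(E)-3,7-dimethylocta-2,6-dienyl]-5,7-bis(triisopropylsilyloxy)chroman-4-one, via aryllithium 22 (not isolated), via lithium hemiaminal 23 (not isolated)
Conditions: n-BuLi (1.1 equiv), THF, −78 °C; then AcOH, −78 °C → rt
Reagents that add atoms: none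
Why: Parham cyclisation: iodine–lithium exchange at −78 °C outruns addition of n-BuLi to the amide, aryllithium 22 adds 6-exo to the Weinreb amide, and the chelated tetrahedral intermediate 23 releases the ketone only on the acidic quench, so neither over-addition nor base-induced opening at C2 should occur.

**Step 11**
Reactants: 24 (S)-2-[3,4-bis(tert-butyldimethylsilyloxy)phenyl]-6-[(E)-3,7-dimethylocta-2,6-dienyl]-5,7-bis(triisopropylsilyloxy)chroman-4-one
Product: 25 nymphaeol A
Conditions: Bu4NF/AcOH (1:1, 6 equiv), THF, 0 °C → rt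
Reagents that add atoms: none
Why: Fluoride cleaves all four aryl silyl ethers, and the acetic acid buffer keeps the phenols protonated, which should suppress the phenoxide-driven retro-oxa-Michael opening that would racemise C2 of a 5-hydroxyflavanone.

**Compound list**
1 | geranyl bromide, (E)-1-bromo-3,7-dimethylocta-2,6-diene | CC(C)=CCC/C(C)=C/CBr | starting material
2 | ethynylmagnesium bromide | C#C[Mg]Br | starting material
3 | (E)-5,9-dimethyldeca-4,8-dien-1-yne | CC(C)=CCC/C(C)=C/CC#C | intermediate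
4 | lithium acetylide of 3 | CC(C)=CCC/C(C)=C/CC#C[Li] | intermediate
5 | lithium (E)-5,9-dimethyldeca-4,8-dien-1-yn-1-olate (ynolate) | CC(C)=CCC/C(C)=C/CC#C[O-].[Li+] | intermediate
6 | (E)-5,9-dimethyldeca-4,8-dien-1-ynyl triisopropylsilyl ether | CC(C)=CCC/C(C)=C/CC#CO[Si](C(C)C)(C(C)C)C(C)C | intermediate
7 | methyl 3,4-dihydroxybenzoate | COC(=O)c1ccc(O)c(O)c1 | starting material
8 | methyl 3,4-bis(tert-butyldimethylsilyloxy)benzoate | COC(=O)c1ccc(O[Si](C)(C)C(C)(C)C)c(O[Si](C)(C)C(C)(C)C)c1 | intermediate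
9 | N-methoxy-N-methylacetamide | CC(=O)N(C)OC | starting material
10 | lithium enolate of 9 | [Li+].[O-]C(=C)N(C)OC | intermediate
11 | 3-[3,4-bis(tert-butyldimethylsilyloxy)phenyl]-N-methoxy-N-methyl-3-oxopropanamide | CON(C)C(=O)CC(=O)c1ccc(O[Si](C)(C)C(C)(C)C)c(O[Si](C)(C)C(C)(C)C)c1 | intermediate
12 | (S)-3-[3,4-bis(tert-butyldimethylsilyloxy)phenyl]-3-hydroxy-N-methoxy-N-methylpropanamide | CON(C)C(=O)C[C@@H](c1ccc(O[Si](C)(C)C(C)(C)C)c(O[Si](C)(C)C(C)(C)C)c1)O | intermediate
13 | 3-ethoxycyclobut-2-en-1-one | CCOC1=CC(=O)C1 | starting material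
14 | (S)-3-[3,4-bis(tert-butyldimethylsilyloxy)phenyl]-N-methoxy-N-methyl-3-[(3-oxocyclobut-1-en-1-yl)oxy]propanamide | CON(C)C(=O)C[C@@H](c1ccc(O[Si](C)(C)C(C)(C)C)c(O[Si](C)(C)C(C)(C)C)c1)OC1=CC(=O)C1 | intermediate
15 | vinylketene from 14, (S)-3-aryl-N-methoxy-N-methyl-3-[(4-oxobuta-1,3-dien-2-yl)oxy]propanamide | CON(C)C(=O)C[C@@H](c1ccc(O[Si](C)(C)C(C)(C)C)c(O[Si](C)(C)C(C)(C)C)c1)OC(=C)C=C=O | intermediate
16 | 2-geranyl-3-(triisopropylsilyloxy)-4-[1-(alkoxy)vinyl]cyclobut-2-enone, the [2+2] adduct of 15 and 6 | CC(C)=CCC/C(C)=C/CC1=C(O[Si](C(C)C)(C(C)C)C(C)C)C(C(=C)O[C@@H](CC(=O)N(C)OC)c2ccc(O[Si](C)(C)C(C)(C)C)c(O[Si](C)(C)C(C)(C)C)c2)C1=O | intermediate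
17 | dienylketene from opening of 16 (ketene and terminal vinyl cis on the central alkene) | CC(C)=CCC/C(C)=C/CC(=C=O)/C(O[Si](C(C)C)(C(C)C)C(C)C)=C\C(=C)O[C@@H](CC(=O)N(C)OC)c1ccc(O[Si](C)(C)C(C)(C)C)c(O[Si](C)(C)C(C)(C)C)c1 | intermediate
18 | cyclohexa-2,4-dienone tautomer of 19 | CC(C)=CCC/C(C)=C/CC1=C(O[Si](C(C)C)(C(C)C)C(C)C)C=C(O[C@@H](CC(=O)N(C)OC)c2ccc(O[Si](C)(C)C(C)(C)C)c(O[Si](C)(C)C(C)(C)C)c2)CC1=O | intermediate
19 | (S)-3-[3,4-bis(tert-butyldimethylsilyloxy)phenyl]-3-{4-[(E)-3,7-dimethylocta-2,6-dienyl]-3-hydroxy-5-(triisopropylsilyloxy)phenoxy}-N-methoxy-N-methylpropanamide | CC(C)=CCC/C(C)=C/Cc1c(O)cc(O[C@@H](CC(=O)N(C)OC)c2ccc(O[Si](C)(C)C(C)(C)C)c(O[Si](C)(C)C(C)(C)C)c2)cc1O[Si](C(C)C)(C(C)C)C(C)C | intermediate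
20 | (S)-3-[3,4-bis(tert-butyldimethylsilyloxy)phenyl]-3-{4-[(E)-3,7-dimethylocta-2,6-dienyl]-3,5-bis(triisopropylsilyloxy)phenoxy}-N-methoxy-N-methylpropanamide | CC(C)=CCC/C(C)=C/Cc1c(O[Si](C(C)C)(C(C)C)C(C)C)cc(O[C@@H](CC(=O)N(C)OC)c2ccc(O[Si](C)(C)C(C)(C)C)c(O[Si](C)(C)C(C)(C)C)c2)cc1O[Si](C(C)C)(C(C)C)C(C)C | intermediate
21 | (S)-3-[3,4-bis(tert-butyldimethylsilyloxy)phenyl]-3-{4-[(E)-3,7-dimethylocta-2,6-dienyl]-2-iodo-3,5-bis(triisopropylsilyloxy)phenoxy}-N-methoxy-N-methylpropanamide | CC(C)=CCC/C(C)=C/Cc1c(O[Si](C(C)C)(C(C)C)C(C)C)cc(O[C@@H](CC(=O)N(C)OC)c2ccc(O[Si](C)(C)C(C)(C)C)c(O[Si](C)(C)C(C)(C)C)c2)c(I)c1O[Si](C(C)C)(C(C)C)C(C)C | intermediate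
22 | aryllithium from 21 (Li in place of I) | CC(C)=CCC/C(C)=C/Cc1c(O[Si](C(C)C)(C(C)C)C(C)C)cc(O[C@@H](CC(=O)N(C)OC)c2ccc(O[Si](C)(C)C(C)(C)C)c(O[Si](C)(C)C(C)(C)C)c2)c([Li])c1O[Si](C(C)C)(C(C)C)C(C)C | intermediate
23 | lithium alkoxide of the C4 N-methoxy-N-methyl hemiaminal of 24 | CC(C)=CCC/C(C)=C/Cc1c(O[Si](C(C)C)(C(C)C)C(C)C)cc2c(c1O[Si](C(C)C)(C(C)C)C(C)C)C(O[Li])(N(C)OC)C[C@@H](c1ccc(O[Si](C)(C)C(C)(C)C)c(O[Si](C)(C)C(C)(C)C)c1)O2 | intermediate
24 | (S)-2-[3,4-bis(tert-butyldimethylsilyloxy)phenyl]-6-[(E)-3,7-dimethylocta-2,6-dienyl]-5,7-bis(triisopropylsilyloxy)chroman-4-one | CC(C)=CCC/C(C)=C/Cc1c(O[Si](C(C)C)(C(C)C)C(C)C)cc2c(c1O[Si](C(C)C)(C(C)C)C(C)C)C(=O)C[C@@H](c1ccc(O[Si](C)(C)C(C)(C)C)c(O[Si](C)(C)C(C)(C)C)c1)O2 | intermediate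
25 | nymphaeol A, (S)-2-(3,4-dihydroxyphenyl)-6-[(E)-3,7-dimethylocta-2,6-dienyl]-5,7-dihydroxychroman-4-one | CC(C)=CCC/C(C)=C/Cc1c(O)cc2c(c1O)C(=O)C[C@@H](c1ccc(O)c(O)c1)O2 | target

**Step count and risks**
Total: 11 steps. Longest linear sequence: 9 steps (steps 3–11, from methyl 3,4-dihydroxybenzoate); the alkyne branch (steps 1–2) joins at step 7.

Step 7 is the most likely to fail. The vinylogous ester resonance of the alkoxycyclobutenone may slow the first ring opening so much that acylation of the product phenol by the ketene, or thermal ionisation of the electron-rich benzylic C–O bond, outruns the cascade. The fallback gives up the annulation and builds ring A from a bought phloroglucinol core, forming O1–C2 at the stereocentre. It sets out from 11 and 1 and returns at 20. Keto amide 11 would be reduced with RuCl[(R,R)-TsDPEN](p-cymene) under the conditions of step 5 to the (R)-hydroxy amide F1. Phloroglucinol F2 would be C-geranylated with 1 (DBU, THF) to 2-geranylphloroglucinol F3 and persilylated (iPr3SiCl, imidazole, DMF) to the tris(triisopropylsilyl) ether F4. The one silyl ether not flanked by the side chain would then be removed with one equivalent of Bu4NF at −78 °C to give 4-geranyl-3,5-bis(triisopropylsilyloxy)phenol F5. Mitsunobu coupling of F1 with F5 (PPh3, DIAD, toluene, 0 °C) should give 20 with inversion.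

Step 6 is next. The exchange equilibrium may stay on the ethanol side with a hindered secondary alcohol, and the acid may ionise the benzylic C–O bond, leading to racemisation or elimination to the cinnamamide. The fallback forms the bond at carbon with inversion instead of at the ring. It sets out from 11 and 13 and returns at 14. The (R)-hydroxy amide F1 would be made from 11 as above, and 13 would be hydrolysed (dilute aqueous HCl) to cyclobutane-1,3-dione F6. Mitsunobu O-alkylation of this acidic dione with F1 (PPh3, DIAD, THF, 0 °C) should give 14.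

Step 10 is third. After iodine–lithium exchange, migration of the neighbouring silyl group from oxygen to carbon, or deprotonation next to the amide with loss of the aryloxide, may compete with ring closure. The fallback avoids the aryllithium. It sets out from 21 and returns at 24. The Weinreb amide would be reduced with iBu2AlH (THF, −78 °C) to the aldehyde F7. A neutral intramolecular Nozaki–Hiyama–Kishi reaction (CrCl2, NiCl2 cat., DMF, rt) should close ring C to the chroman-4-ol F8 as a mixture of C4 epimers. Dess–Martin oxidation (NaHCO3, CH2Cl2) would then give 24.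

**Further compounds**
F1 | step 7 | (R)-3-[3,4-bis(tert-butyldimethylsilyloxy)phenyl]-3-hydroxy-N-methoxy-N-methylpropanamide | CON(C)C(=O)C[C@H](c1ccc(O[Si](C)(C)C(C)(C)C)c(O[Si](C)(C)C(C)(C)C)c1)O
F2 | step 7 | phloroglucinol (benzene-1,3,5-triol, bought) | Oc1cc(O)cc(O)c1
F3 | step 7 | 2-[(E)-3,7-dimethylocta-2,6-dienyl]benzene-1,3,5-triol | CC(C)=CCC/C(C)=C/Cc1c(O)cc(O)cc1O
F4 | step 7 | 2-[(E)-3,7-dimethylocta-2,6-dienyl]-1,3,5-tris(triisopropylsilyloxy)benzene | CC(C)=CCC/C(C)=C/Cc1c(O[Si](C(C)C)(C(C)C)C(C)C)cc(O[Si](C(C)C)(C(C)C)C(C)C)cc1O[Si](C(C)C)(C(C)C)C(C)C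
F5 | step 7 | 4-[(E)-3,7-dimethylocta-2,6-dienyl]-3,5-bis(triisopropylsilyloxy)phenol | CC(C)=CCC/C(C)=C/Cc1c(O[Si](C(C)C)(C(C)C)C(C)C)cc(O)cc1O[Si](C(C)C)(C(C)C)C(C)C
F6 | step 6 | cyclobutane-1,3-dione | O=C1CC(=O)C1
F7 | step 10 | (S)-3-[3,4-bis(tert-butyldimethylsilyloxy)phenyl]-3-{4-[(E)-3,7-dimethylocta-2,6-dienyl]-2-iodo-3,5-bis(triisopropylsilyloxy)phenoxy}propanal | CC(C)=CCC/C(C)=C/Cc1c(O[Si](C(C)C)(C(C)C)C(C)C)cc(O[C@@H](CC=O)c2ccc(O[Si](C)(C)C(C)(C)C)c(O[Si](C)(C)C(C)(C)C)c2)c(I)c1O[Si](C(C)C)(C(C)C)C(C)C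
F8 | step 10 | (2S)-2-[3,4-bis(tert-butyldimethylsilyloxy)phenyl]-6-[(E)-3,7-dimethylocta-2,6-dienyl]-5,7-bis(triisopropylsilyloxy)chroman-4-ol (both C4 epimers) | CC(C)=CCC/C(C)=C/Cc1c(O[Si](C(C)C)(C(C)C)C(C)C)cc2c(c1O[Si](C(C)C)(C(C)C)C(C)C)C(O)C[C@@H](c1ccc(O[Si](C)(C)C(C)(C)C)c(O[Si](C)(C)C(C)(C)C)c1)O2
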